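## Retrosynthetic overview

- The only ring to be made is the oxirane. It is closed in the last step by enantioselective oxygen transfer to the alkene of the fully acylated 8,9-dehydrothymol-type precursor, the same order as the presumed biogenesis (dehydrothymol, then C10 oxygenation and acylation, then epoxidation).
- That alkene diester comes from its 7-aldehyde by hydride reduction, so the benzylic alcohol never competes in the acylations.
- The two different esters go on one at a time: lipase for the aliphatic OH, then acyl chloride for the phenol.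
- The 2-arylallyl alcohol skeleton is made in one pot from 4-bromo-3-hydroxybenzaldehyde by borylation and Suzuki coupling with 2-bromoallyl alcohol.
- Ring order: the benzene ring is bought; the oxirane is formed last and not handled afterwards.

The route is written for the enantiomer of the lactam ketone that delivers oxygen to the Si face of the aryl-bearing alkene carbon (giving R); the ketone can be made from either D- or L-glucose, and the measured sense decides which is used.

## Route

Step 1
Reactants: 1 4-bromo-3-hydroxybenzaldehyde; 2 2-bromoprop-2-en-1-ol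
Product: 4 3-hydroxy-4-(3-hydroxyprop-1-en-2-yl)benzaldehyde, via aryl pinacol boronate 3 (not isolated)
Conditions: B2pin2 (1.2 equiv), Pd(dppf)Cl2 (3 mol %), KOAc (3 equiv), 1,4-dioxane, 90 °C; then 2 (1.5 equiv), 2 M aq. K2CO3, 80 °C
Reagents that add atoms: bis(pinacolato)diboron, CC1(C)OB(OC1(C)C)B1OC(C)(C)C(C)(C)O1 (supplies the boryl group of 3; none of its atoms remain in 4)
Why: One-pot Miyaura borylation then Suzuki–Miyaura coupling: the bromide para to the formyl group adds readily to zerovalent palladium, KOAc-mediated transmetalation with B2pin2 gives 3, and after aqueous K2CO3 is added the same catalyst couples 3 with vinyl bromide 2 without protecting the phenol, aldehyde or allylic alcohol; no stereocentre is formed.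

Step 2
Reactants: 4 3-hydroxy-4-(3-hydroxyprop-1-en-2-yl)benzaldehyde
Product: 5 2-(4-formyl-2-hydroxyphenyl)prop-2-en-1-yl pentanoate
Conditions: pentanoic anhydride (1.5 equiv), Novozym 435 (immobilised Candida antarctica lipase B), MTBE–THF, 40 °C
Reagents that add atoms: pentanoic anhydride, CCCCC(=O)OC(=O)CCCC
Why: Lipase-catalysed chemoselective acylation: this lipase acylates primary aliphatic alcohols but not phenols (as with tyrosol-type substrates), so only the allylic OH is esterified and the mono-ester is easily purified; no stereocentre.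

Step 3
Reactants: 5 2-(4-formyl-2-hydroxyphenyl)prop-2-en-1-yl pentanoate
Product: 6 2-[4-formyl-2-(2-methylpropanoyloxy)phenyl]prop-2-en-1-yl pentanoate
Conditions: 2-methylpropanoyl chloride (1.2 equiv), K2CO3 (2 equiv), MeCN, 0 °C to rt
Reagents that add atoms: 2-methylpropanoyl chloride, CC(C)C(Cl)=O
Why: Phenoxide O-acylation of the only remaining hydroxyl; the aldehyde and the allyl ester are inert to K2CO3 and acyl chloride at this temperature; no stereocentre.

Step 4
Reactants: 6 2-[4-formyl-2-(2-methylpropanoyloxy)phenyl]prop-2-en-1-yl pentanoate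
Product: 7 2-[4-(hydroxymethyl)-2-(2-methylpropanoyloxy)phenyl]prop-2-en-1-yl pentanoate
Conditions: NaBH4 (0.5 equiv), THF–EtOH 4:1, −30 °C, 20 min; then water (pH 7 buffer)
Reagents that add atoms: none
Why: Chemoselective borohydride reduction: an aryl aldehyde is reduced by NaBH4 within minutes at −30 °C, far faster than the aryl or alkyl ester, and the 1,1-disubstituted alkene is untouched; no stereocentre.

Step 5
Reactants: 7 2-[4-(hydroxymethyl)-2-(2-methylpropanoyloxy)phenyl]prop-2-en-1-yl pentanoate
Product: 8 [(2R)-2-[4-(hydroxymethyl)-2-(2-methylpropanoyloxy)phenyl]oxiran-2-yl]methyl pentanoate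
Conditions: Shi N-aryl spiro-morpholin-3-one (lactam) ketone (0.3 equiv, the enantiomer that delivers the R epoxide), Oxone (2KHSO5·KHSO4·K2SO4, 1.8 equiv) and aq. K2CO3 added together by syringe pump over 6 h, Bu4NHSO4 (cat.), DME–dimethoxymethane / K2CO3–AcOH buffer (pH 9.3, Na2EDTA), −10 °C
Reagents that add atoms: potassium peroxymonosulfate (active salt of Oxone), [K+].[O-]S(=O)(=O)OO
Why: Shi asymmetric epoxidation, used as a late-stage epoxidase-like oxidation of the fully acylated 1,1-disubstituted alkene: the chiral dioxirane formed in situ from this ketone (the catalyst type developed for α-substituted styrenes) transfers oxygen through a planar-like transition state with the aryl group over the lactam, to the Si face of the aryl-bearing alkene carbon (the face from which CH2O2CBu, aryl and =CH2 run counterclockwise), which sets the (R) quaternary centre in the final step so nothing can scramble it afterwards, while the primary alcohol and both esters tolerate buffered dioxirane at −10 °C.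

## Compound list

1 | 4-bromo-3-hydroxybenzaldehyde | O=Cc1ccc(Br)c(O)c1 | starting material
2 | 2-bromoprop-2-en-1-ol | OCC(Br)=C | starting material
3 | 3-hydroxy-4-(4,4,5,5-tetramethyl-1,3,2-dioxaborolan-2-yl)benzaldehyde | O=Cc1ccc(B2OC(C)(C)C(C)(C)O2)c(O)c1 | intermediate
4 | 3-hydroxy-4-(3-hydroxyprop-1-en-2-yl)benzaldehyde | O=Cc1ccc(C(=C)CO)c(O)c1 | intermediate
5 | 2-(4-formyl-2-hydroxyphenyl)prop-2-en-1-yl pentanoate | CCCCC(=O)OCC(=C)c1ccc(C=O)cc1O | intermediate
6 | 2-[4-formyl-2-(2-methylpropanoyloxy)phenyl]prop-2-en-1-yl pentanoate | CCCCC(=O)OCC(=C)c1ccc(C=O)cc1OC(=O)C(C)C | intermediate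
7 | 2-[4-(hydroxymethyl)-2-(2-methylpropanoyloxy)phenyl]prop-2-en-1-yl pentanoate | CCCCC(=O)OCC(=C)c1ccc(CO)cc1OC(=O)C(C)C | intermediate
8 | [(2R)-2-[4-(hydroxymethyl)-2-(2-methylpropanoyloxy)phenyl]oxiran-2-yl]methyl pentanoate | CCCCC(=O)OC[C@@]1(c2ccc(CO)cc2OC(=O)C(C)C)CO1 | target

## Step count and risks

Total steps: 5. Longest linear sequence: 5.

**Step 5 (most likely to fail).** Enantioselectivity for α-substituted styrenes with this catalyst class is typically 60–90% ee. Here the ortho acyloxy group twists the arene, the allylic ester deactivates the alkene, and the benzylic alcohol could be slowly over-oxidised. A modest ee shortfall is corrected by preparative chiral HPLC. If the method itself fails, the fallback switches to hydroxyl-directed epoxidation, setting out from 4 and returning at 8. Phenoxide-selective acylation of 4 (2-methylpropanoyl chloride 1.0 equiv, K2CO3, MeCN, 0 °C) gives 5-formyl-2-(3-hydroxyprop-1-en-2-yl)phenyl 2-methylpropanoate F1, which is used at once. Sharpless asymmetric epoxidation (Ti(OiPr)4, L-(+)-diisopropyl tartrate, tBuOOH, 4 Å sieves, CH2Cl2, −20 °C) gives 5-formyl-2-[(2S)-2-(hydroxymethyl)oxiran-2-yl]phenyl 2-methylpropanoate F2. The natural tartrate gives the 2S series, which has the spatial arrangement of the target. Acylation without alkoxide base (pentanoic anhydride, pyridine, 0 °C, so no Payne-type scrambling) gives [(2R)-2-[4-formyl-2-(2-methylpropanoyloxy)phenyl]oxiran-2-yl]methyl pentanoate F3. NaBH4 under the step 4 conditions then delivers 8.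

**Step 1.** The free ortho-hydroxy boronate may protodeboronate, and the product could cyclise under palladium. The fallback installs the C10 oxygen by allylic C–H functionalisation, setting out from 1 and returning at 6. Suzuki coupling of 1 with 2-isopropenyl-4,4,5,5-tetramethyl-1,3,2-dioxaborolane (Pd(dppf)Cl2, K2CO3, dioxane–water, 80 °C) gives 3-hydroxy-4-(prop-1-en-2-yl)benzaldehyde F4. Acylation (2-methylpropanoyl chloride, K2CO3, MeCN) gives 5-formyl-2-(prop-1-en-2-yl)phenyl 2-methylpropanoate F5. Ene-type allylic bromination (N-bromosuccinimide, cat. TsOH, THF, reflux) gives 2-(3-bromoprop-1-en-2-yl)-5-formylphenyl 2-methylpropanoate F6. Displacement with caesium pentanoate (pentanoic acid, Cs2CO3, DMF, rt) gives 6.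

**Step 4.** The aryl ester could be cleaved or transferred by borohydride or the alkoxide formed. The fallback reduces before the aryl ester exists, setting out from 5 and returning at 7. NaBH4 in EtOH at 0 °C on 5 gives 2-[2-hydroxy-4-(hydroxymethyl)phenyl]prop-2-en-1-yl pentanoate F7. Phenoxide-selective acylation (2-methylpropanoyl chloride 1.0 equiv, K2CO3, MeCN, 0 °C), which leaves the benzylic alcohol free, gives 7.

## Further compounds

F1 | step 5 | 5-formyl-2-(3-hydroxyprop-1-en-2-yl)phenyl 2-methylpropanoate | CC(C)C(=O)Oc1cc(C=O)ccc1C(=C)CO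
F2 | step 5 | 5-formyl-2-[(2S)-2-(hydroxymethyl)oxiran-2-yl]phenyl 2-methylpropanoate | OC[C@@]1(c2ccc(C=O)cc2OC(=O)C(C)C)CO1
F3 | step 5 | [(2R)-2-[4-formyl-2-(2-methylpropanoyloxy)phenyl]oxiran-2-yl]methyl pentanoate | CCCCC(=O)OC[C@@]1(c2ccc(C=O)cc2OC(=O)C(C)C)CO1
F4 | step 1 | 3-hydroxy-4-(prop-1-en-2-yl)benzaldehyde | CC(=C)c1ccc(C=O)cc1O
F5 | step 1 | 5-formyl-2-(prop-1-en-2-yl)phenyl 2-methylpropanoate | CC(=C)c1ccc(C=O)cc1OC(=O)C(C)C
F6 | step 1 | 2-(3-bromoprop-1-en-2-yl)-5-formylphenyl 2-methylpropanoate | BrCC(=C)c1ccc(C=O)cc1OC(=O)C(C)C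
F7 | step 4 | 2-[2-hydroxy-4-(hydroxymethyl)phenyl]prop-2-en-1-yl pentanoate | CCCCC(=O)OCC(=C)c1ccc(CO)cc1O
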